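A small charge of catalyst E, 8.8 µM against 0.010 M of substrate D, has to empty a pool that leaves by two exits, and what I want is the share taken by each.

    D ⇌ L, settled at all times (K1 = 3.2)
    E + L → E + Q (k2 = 1900 M⁻¹ s⁻¹)
    D + E → E + G (k3 = 5000 M⁻¹ s⁻¹)
    E ⇌ Z (K4 = 0.69, k4 = 0.044 s⁻¹)

D 0.010 M; E 8.8 µM; time 30 min

- at 30 min, what has stopped the reaction, if anything has (L counts as not reacted) (forward and back rates have come level / no working catalyst is left / it is still moving / all of D has reacted)
- part of the D that has turned into other species by 30 min (L does not count)
- amount of G at 30 min, in percent of the D charged

- in a conversion L counts as not yet reacted
- the reaction counts as stopped when no species that holds the D changes by six tenths of a point or more over the second half of the time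
- run time (flask): 30 min

D and L stay balanced, with L standing at 3.2 times D. G therefore forms with constant 5000 M⁻¹ s⁻¹ on D, and Q with 1900 M⁻¹ s⁻¹ on L, which is 6080 M⁻¹ s⁻¹ when measured on D. Free E multiplies both rates alike, so it cancels from their ratio. I carry one quantity, the branching share S (the selectivity factor written as a share): the constant of the G exit over the sum of both exits' constants, each measured on D. It gives S = 45.1%, smaller than the Q exit's part.

The second way goes through times. With E as charged, the half-life of D by the step to G alone is 0.26 min, and that of L by the step to Q alone is 0.69 min. Weighting each exit's speed by the balance of the pool gives 45.3%. This is the first way rewritten and no check on it: each half-life is one common number divided by its constant and by E, so that number and E cancel and the expression for S returns, and the small gap from S comes from rounding the two half-lives.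

S becomes the yield once the pool has drained. With Z balanced against E, the pool's time constant is 72.8 s, and the run lasts 24.7 such times, so hardly any of the pool stays.

The forecast gives all of D has reacted, conversion 100% and G 45.1%, and says “The G share is then fixed by the rate ratio of the two channels”.

The flask gives all of D has reacted, conversion 100% and G 45.1%, which is S. The half-life of D by the step to G alone, 0.26 min, is far shorter than the run of 30 min, and at 15.0 min the flask holds D 0%, L 0%, G 45.1% and Q 54.9%. In the neighbour flask with E at 3.5 × 10⁻⁶ M, S again stands for the yield, and that flask ends with D 0% and G 45.1%.

The numbers belong to no real substance; the rest is arithmetic.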